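## Retrosynthetic overview

1. The butenolide is made last, by lactonisation of a (Z)-γ-hydroxy enoate. That enoate comes from a Z-selective Horner–Wadsworth–Emmons reaction on an α-oxygenated aldehyde, and the butenolide C5 (R) centre is set by L-proline α-aminoxylation.
2. The aldehyde comes from a two-carbon homologation of an (E)-allylic bromide, made by SeO2 oxidation of a prenyl terminus.
3. The 2H-chromene is made first, by ring-closing metathesis of an o-vinylaryl linalyl ether. The quaternary C2 (S) centre is bought as (S)-linalool and attached by SNAr, so its C–O bond is never broken.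
4. Ring order: chromene (step 3), then butenolide (step 11).

Assumptions: (S)-(+)-linalool is purchased in high ee, and N-cyclohexylacetaldimine is purchased (otherwise condensed from acetaldehyde and cyclohexylamine). Numbered compounds are building blocks, intermediates and the target; bulk reagents are given by name and SMILES in each step.

## Route

**Step 1**
Reactants: 1, (S)-(+)-linalool; 2, 5-bromo-2-fluoro-3-methylbenzaldehyde
Product: 3, 5-bromo-2-{[(3S)-3,7-dimethylocta-1,6-dien-3-yl]oxy}-3-methylbenzaldehyde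
Conditions: KH, THF/DMF, 0 °C; then 2, 0 °C → rt
Reagents that add atoms: none (all atoms from 1 and 2)
Why: SNAr of the tertiary potassium alkoxide on the fluoride activated by the ortho-CHO; the carbinol C–O bond is not touched, so the (S) centre is carried over unchanged.

**Step 2**
Reactants: 3; 4, methyltriphenylphosphonium bromide
Product: 5, 5-bromo-2-{[(3S)-3,7-dimethylocta-1,6-dien-3-yl]oxy}-1-methyl-3-vinylbenzene
Conditions: Ph3PCH3Br, KOtBu, THF, 0 °C → rt
Reagents that add atoms: 4, methyltriphenylphosphonium bromide, C[P+](c1ccccc1)(c1ccccc1)c1ccccc1.[Br-] (gives the CH2)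
Why: Wittig methylenation of a non-enolisable aryl aldehyde; no stereocentre is involved.

**Step 3**
Reactants: 5
Product: 6, (2S)-6-bromo-2,8-dimethyl-2-(4-methylpent-3-en-1-yl)-2H-chromene
Conditions: Grubbs II (3 mol %), CH2Cl2 (5 mM), 40 °C
Reagents that add atoms: none
Why: Ring-closing metathesis of the two terminal vinyl groups closes the six-membered chromene (ethylene lost); the trisubstituted prenyl alkene reacts far more slowly, and the quaternary centre is a spectator.

**Step 4**
Reactants: 6
Product: 7, (2S)-2,8-dimethyl-2-(4-methylpent-3-en-1-yl)-2H-chromen-6-ol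
Conditions: n-BuLi, THF, −78 °C; B(OMe)3, −78 → 0 °C; then H2O2, aq NaOH, 0 °C
Reagents that add atoms: hydrogen peroxide, OO (the phenol O); trimethyl borate COB(OC)OC is transient
Why: Br–Li exchange, borylation and oxidative ipso-hydroxylation; the alkenes are inert to alkaline peroxide.

**Step 5**
Reactants: 7; 8, tert-butyldimethylsilyl chloride
Product: 9, (2S)-6-(tert-butyldimethylsilyloxy)-2,8-dimethyl-2-(4-methylpent-3-en-1-yl)-2H-chromene
Conditions: TBSCl, imidazole, DMF, rt
Reagents that add atoms: 8, TBSCl, CC(C)(C)[Si](C)(C)Cl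
Why: Silylation masks the oxidation-prone, acidic phenol for the SeO2, aza-enolate and HWE steps.

**Step 6**
Reactants: 9
Product: 10, (2E)-5-[(2S)-6-(tert-butyldimethylsilyloxy)-2,8-dimethyl-2H-chromen-2-yl]-2-methylpent-2-en-1-ol
Conditions: SeO2 (0.5 equiv), t-BuOOH, salicylic acid (cat.), CH2Cl2, 0 °C → rt; then NaBH4, MeOH, 0 °C (returns any enal)
Reagents that add atoms: selenium dioxide, O=[Se]=O (O), with tert-butyl hydroperoxide CC(C)(C)OO as re-oxidant
Why: Sharpless-type SeO2 allylic oxidation (ene, then [2,3] shift) hydroxylates the (E)-methyl of the trisubstituted alkene; the chromene alkene has no allylic C–H.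

**Step 7**
Reactants: 10
Product: 11, (2S)-2-[(3E)-5-bromo-4-methylpent-3-en-1-yl]-6-(tert-butyldimethylsilyloxy)-2,8-dimethyl-2H-chromene
Conditions: CBr4, PPh3, CH2Cl2, 0 °C
Reagents that add atoms: carbon tetrabromide, BrC(Br)(Br)Br (Br)
Why: Appel bromination of the primary allylic alcohol under neutral conditions keeps the E geometry.

**Step 8**
Reactants: 11; 12, N-cyclohexylacetaldimine
Product: 13, (4E)-7-[(2S)-6-(tert-butyldimethylsilyloxy)-2,8-dimethyl-2H-chromen-2-yl]-4-methylhept-4-enal
Conditions: 12, LDA, THF, −78 °C; then 11, −78 → 0 °C; aq oxalic acid, rt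
Reagents that add atoms: 12, CC=NC1CCCCC1 (two carbons); water, O (aldehyde oxygen)
Why: Stork metalloenamine (aza-enolate) SN2 alkylation of the allylic bromide, then imine hydrolysis, gives the two-carbon-homologated aldehyde.

**Step 9**
Reactants: 14, ethyl 2-(diphenoxyphosphoryl)acetate; 15, 5-bromo-2-methylpent-2-ene
Product: 16, ethyl 2-(diphenoxyphosphoryl)-6-methylhept-5-enoate
Conditions: NaH, DMSO, rt → 50 °C
Reagents that add atoms: none beyond 14 and 15
Why: SN2 α-alkylation of the phosphonoacetate anion gives the Ando-type reagent carrying the butenolide α-side chain.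

**Step 10**
Reactants: 13; 17, nitrosobenzene; 16
Product: 18, ethyl (2Z,4R,6E)-4-(anilinooxy)-9-[(2S)-6-(tert-butyldimethylsilyloxy)-2,8-dimethyl-2H-chromen-2-yl]-6-methyl-2-(4-methylpent-3-en-1-yl)nona-2,6-dienoate
Conditions: L-proline (20 mol %), PhNO (1.0 equiv), MeCN, −20 °C; then added to 16/NaH, THF, −78 → −20 °C
Reagents that add atoms: 17, nitrosobenzene, O=Nc1ccccc1 (O and NHPh); 16 (C2, C3 and side chain of the lactone)
Why: Proline enamine α-aminoxylation (O-selective nitroso aldol) with L-proline gives the (R) C–O centre; the labile aldehyde is trapped in situ by an Ando Z-selective HWE olefination.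

**Step 11**
Reactants: 18
Product: 19, (5R)-5-{(2E)-5-[(2S)-6-(tert-butyldimethylsilyloxy)-2,8-dimethyl-2H-chromen-2-yl]-2-methylpent-2-en-1-yl}-3-(4-methylpent-3-en-1-yl)furan-2(5H)-one
Conditions: Cu(OAc)2 (30 mol %), EtOH, rt; then PPTS (cat.), toluene, 40 °C
Reagents that add atoms: none
Why: Cu(II)-mediated N–O cleavage frees the γ-hydroxyl, which lactonises onto the cis ester (EtOH lost); only the Z-enoate can close, and the C5 centre is not touched.

**Step 12**
Reactants: 19
Product: 20, tuberatolide B
Conditions: TBAF/AcOH (1:1), THF, 0 °C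
Reagents that add atoms: none
Why: Fluoride desilylation of the aryl silyl ether, buffered with AcOH so the base-sensitive butenolide γ-centre does not epimerise.

## Compound list

1 | (S)-(+)-linalool | CC(C)=CCC[C@](C)(O)C=C | starting material
2 | 5-bromo-2-fluoro-3-methylbenzaldehyde | O=Cc1cc(Br)cc(C)c1F | starting material
3 | 5-bromo-2-{[(3S)-3,7-dimethylocta-1,6-dien-3-yl]oxy}-3-methylbenzaldehyde | CC(C)=CCC[C@](C)(Oc1c(C)cc(Br)cc1C=O)C=C | intermediate
4 | methyltriphenylphosphonium bromide | C[P+](c1ccccc1)(c1ccccc1)c1ccccc1.[Br-] | starting material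
5 | 5-bromo-2-{[(3S)-3,7-dimethylocta-1,6-dien-3-yl]oxy}-1-methyl-3-vinylbenzene | CC(C)=CCC[C@](C)(Oc1c(C)cc(Br)cc1C=C)C=C | intermediate
6 | (2S)-6-bromo-2,8-dimethyl-2-(4-methylpent-3-en-1-yl)-2H-chromene | CC(C)=CCC[C@@]1(C)C=Cc2cc(Br)cc(C)c2O1 | intermediate
7 | (2S)-2,8-dimethyl-2-(4-methylpent-3-en-1-yl)-2H-chromen-6-ol | CC(C)=CCC[C@@]1(C)C=Cc2cc(O)cc(C)c2O1 | intermediate
8 | tert-butyldimethylsilyl chloride | CC(C)(C)[Si](C)(C)Cl | starting material
9 | TBS ether of 7 | CC(C)=CCC[C@@]1(C)C=Cc2cc(O[Si](C)(C)C(C)(C)C)cc(C)c2O1 | intermediate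
10 | (E)-allylic alcohol | OC/C(C)=C/CC[C@@]1(C)C=Cc2cc(O[Si](C)(C)C(C)(C)C)cc(C)c2O1 | intermediate
11 | (E)-allylic bromide | BrC/C(C)=C/CC[C@@]1(C)C=Cc2cc(O[Si](C)(C)C(C)(C)C)cc(C)c2O1 | intermediate
12 | N-cyclohexylacetaldimine | CC=NC1CCCCC1 | starting material
13 | (4E)-7-[(2S)-6-(TBSO)-2,8-dimethyl-2H-chromen-2-yl]-4-methylhept-4-enal | O=CCC/C(C)=C/CC[C@@]1(C)C=Cc2cc(O[Si](C)(C)C(C)(C)C)cc(C)c2O1 | intermediate
14 | ethyl 2-(diphenoxyphosphoryl)acetate | CCOC(=O)CP(=O)(Oc1ccccc1)Oc1ccccc1 | starting material
15 | 5-bromo-2-methylpent-2-ene | CC(C)=CCCBr | starting material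
16 | ethyl 2-(diphenoxyphosphoryl)-6-methylhept-5-enoate | CCOC(=O)C(CCC=C(C)C)P(=O)(Oc1ccccc1)Oc1ccccc1 | intermediate
17 | nitrosobenzene | O=Nc1ccccc1 | starting material
18 | (2Z,4R,6E)-γ-anilinooxy enoate | CCOC(=O)/C(CCC=C(C)C)=C\[C@H](ONc1ccccc1)C/C(C)=C/CC[C@@]1(C)C=Cc2cc(O[Si](C)(C)C(C)(C)C)cc(C)c2O1 | intermediate
19 | O-TBS tuberatolide B | CC(C)=CCCC1=C[C@@H](C/C(C)=C/CC[C@@]2(C)C=Cc3cc(O[Si](C)(C)C(C)(C)C)cc(C)c3O2)OC1=O | intermediate
20 | tuberatolide B | CC(C)=CCCC1=C[C@@H](C/C(C)=C/CC[C@@]2(C)C=Cc3cc(O)cc(C)c3O2)OC1=O | target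

## Summary

Total steps: 12. Longest linear sequence: 11 (steps 1–8, 10–12); step 9 is a one-step side branch.

Steps most likely to fail, with fallbacks:

1. **Step 1 (SNAr).** A hindered tertiary alkoxide attacks a fluoride flanked by CHO and CH3, with the free aldehyde present. Fallback: make the tertiary aryl ether by Pd-catalysed asymmetric allylic etherification of 5-bromo-2-hydroxy-3-methylbenzaldehyde with geranyl methyl carbonate, so the stereocentre is set by the catalyst instead of the chiral pool, then rejoin at 3.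
2. **Step 3 (RCM).** The vinyl group next to the quaternary centre is hindered, and cyclopentene formation with the prenyl alkene could compete. Fallback: avoid metathesis. Hydroborate the vinyl group of (S)-linalool with 9-BBN, do a B-alkyl Suzuki coupling with an o-bromoaryl iodide, close the chroman by Pd-catalysed intramolecular C–O coupling of the tertiary alcohol, and dehydrogenate with DDQ to the chromene.
3. **Step 10 (aminoxylation/Z-olefination).** Risks are nitroso side reactions with the electron-rich alkenes, epimerisation of the α-oxy aldehyde and incomplete Z-selectivity. Fallback: set the C–O centre with an auxiliary. Alkylate bromide 11 with an Evans/Crimmins glycolate imide, convert to the α-silyloxy aldehyde, then Z-olefinate with a Still–Gennari analogue of 16 and lactonise on desilylation.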